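The route rests on cutting the C1–C10 bond: the C1 oxygen, the ring-fusion C10–H and the C9 oxygen form an aldol triad that spans the junction of cyclopentane ring A and cycloheptane ring B. One reversible, magnesium-mediated aldol addition of the C9 enone enolate to the side-chain isopropyl ketone closes ring A and sets C1 and C10 under chelate-driven thermodynamic control. Its precursor is (S)-3,6-dimethyl-6-(4-methyl-3-oxopentyl)cyclohept-2-en-1-one, whose only stereocentre (C4) comes from a copper-catalysed enantioselective conjugate addition to mirror-symmetric 3,6-dimethylcyclohepta-2,6-dien-1-one. Hydroxyl-directed reduction and epoxidation and a late acylation of the tertiary C1 alkoxide complete the target.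

Key step: step 8

Remark: locants follow the target throughout (C1 ester carbon with isopropyl, C2/C3 CH2, C4 quaternary C–CH3, C5 CH2, C6/C7 epoxide carbons with CH3 on C7, C8 CH2, C9 carbinol, C10 ring-fusion CH; ring A = C1–C2–C3–C4–C10, ring B = C4 to C10); α is the face of the C4 methyl group, β the opposite face.

Assumption: the facial sense of the copper–carbene catalyst in step 7 is taken by analogy with simple 3-methylcycloalkenones, and the ligand enantiomer that delivers the S centre is the one employed.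

Step 1
Reactants: 1 2,5-dimethylfuran; 2 1,1,3-trichloropropan-2-one
Product: 5 meso-(1R,5S)-1,5-dimethyl-8-oxabicyclo[3.2.1]oct-6-en-3-one, via oxyallyl cation 3 (not isolated), via dichloro cycloadduct 4 (not isolated)
Conditions: Et3N, CF3CH2OH, 0 °C to rt; then Zn–Cu couple, NH4Cl, MeOH, rt
Reagents that add atoms: none
Why: Base-induced ionisation of 2 in the polar fluorinated alcohol should give oxyallyl cation 3, which undergoes (4+3) cycloaddition across C2 and C5 of the electron-rich furan to 4, and zinc then reduces both α-chloro ketone C–Cl bonds; the product has a mirror plane, so no stereochemical issue arises.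

Step 2
Reactants: 5 meso-(1R,5S)-1,5-dimethyl-8-oxabicyclo[3.2.1]oct-6-en-3-one
Product: 6 meso-(1R,5S)-1,5-dimethyl-8-oxabicyclo[3.2.1]octan-3-one
Conditions: H2 (1 atm), Pd/C, EtOAc, rt
Reagents that add atoms: none
Why: Catalytic hydrogenation should saturate the strained cis-disubstituted bridge alkene without touching the ketone or the bridging ether, and the product stays meso.

Step 3
Reactants: 6 meso-(1R,5S)-1,5-dimethyl-8-oxabicyclo[3.2.1]octan-3-one
Product: 8 3,6-dimethylcyclohepta-2,6-dien-1-one, via hydroxy enone 7 (not isolated)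
Conditions: TsOH·H2O (cat.), PhH, reflux, Dean–Stark, short reaction time
Reagents that add atoms: none
Why: Acid-catalysed β-elimination of the tertiary bridging ether through the enol (retro-oxa-Michael ring opening of an 8-oxabicyclo[3.2.1]octan-3-one) should give 7, whose tertiary β-hydroxy ketone dehydrates with azeotropic removal of water to the cross-conjugated dienone; acid is preferred to base because it avoids retro-aldol cleavage of 7.

Step 4
Reactants: 9 2-methylpropanoyl chloride; 10 ethylene
Product: 11 1-chloro-4-methylpentan-3-one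
Conditions: AlCl3, CH2Cl2, ethylene (1 atm), 0 °C; then ice/aq. HCl
Reagents that add atoms: none
Why: Friedel–Crafts-type acylation of ethylene by the acylium ion followed by chloride capture of the β-cation is the standard entry to β-chloroethyl ketones.

Step 5
Reactants: 11 1-chloro-4-methylpentan-3-one
Product: 12 2-(2-chloroethyl)-2-(propan-2-yl)-1,3-dioxolane
Conditions: HOCH2CH2OH, TsOH·H2O (cat.), PhH, reflux, Dean–Stark
Reagents that add atoms: ethylene glycol, OCCO
Why: Acid-catalysed ketalisation with azeotropic removal of water masks the ketone, and acidic conditions avoid the base-induced loss of HCl to the vinyl ketone.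

Step 6
Reactants: 12 2-(2-chloroethyl)-2-(propan-2-yl)-1,3-dioxolane
Product: 13 2-(2-bromoethyl)-2-(propan-2-yl)-1,3-dioxolane
Conditions: LiBr (excess), 2-butanone, reflux
Reagents that add atoms: lithium bromide, [Li+].[Br-]
Why: Finkelstein-type SN2 halide exchange at the primary carbon, driven by excess bromide, should provide the bromide that allows Grignard formation at room temperature.

Step 7
Reactants: 13 2-(2-bromoethyl)-2-(propan-2-yl)-1,3-dioxolane; 8 3,6-dimethylcyclohepta-2,6-dien-1-one
Product: 17 (S)-3,6-dimethyl-6-(4-methyl-3-oxopentyl)cyclohept-2-en-1-one, via Grignard reagent 14 (not isolated), via magnesium enolate 15 (not isolated), via ketal enone 16 (not isolated)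
Conditions: 13, Mg, THF, 25 °C; then 8, Cu(OTf)2 (cat.), chiral 1-(1-hydroxy-4-methylpentan-2-yl)-3-mesityl-4,5-dihydroimidazolium PF6 (cat.), Et2O, −30 °C; then 2 M HCl, THF, rt
Reagents that add atoms: water, O
Why: Copper-catalysed enantioselective conjugate addition of a Grignard reagent to a β-methyl cycloalkenone should build the quaternary C4 centre, the chiral carbene on copper choosing the enantiotopic face of the two mirror-related enone termini, after which dienolate 15 cannot accept a second alkyl group and the acid work-up protonates it at C10 and hydrolyses the dioxolane of 16.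

Step 8
Reactants: 17 (S)-3,6-dimethyl-6-(4-methyl-3-oxopentyl)cyclohept-2-en-1-one
Product: 20 (3R,3aR,8aS)-3-hydroxy-6,8a-dimethyl-3-(propan-2-yl)-2,3,3a,7,8,8a-hexahydroazulen-4(1H)-one, via magnesium enolate 18 (not isolated), via magnesium aldolate 19 (not isolated)
Conditions: MgBr2·OEt2 (3 equiv), Et3N (3.5 equiv), CH2Cl2, 0 °C to rt; then AcOH, −20 °C; pH 7 buffer
Reagents that add atoms: none
Why: Soft enolisation (MgBr2-activated ketone, Et3N) should reversibly give the C9–C10 magnesium enolate 18, which adds to the side-chain ketone to forge C1–C10; the closest known reaction type is the intramolecular ketone–ketone aldol addition of a 1,6-diketone run under retro-aldol equilibration. Ring A closes in a 5-(enolexo)-exo-trig mode, helped by the quaternary C4 (Thorpe–Ingold effect). C1 is controlled by the six-membered chelate O1–Mg–O9 of aldolate 19, which can form only when the C1 oxygen is cis to C9 on ring A, so equilibration funnels material into that arrangement; C10 is controlled by the expected equilibrium preference for the trans ring fusion (C10–H β, anti to the C4 methyl, isopropyl anti to C9), and the absolute sense of both follows from the fixed C4 centre. The step needs the C10 enolate to win over the C2, γ and isopropyl enolates: closure from C2 onto C9 would give a bridged bicyclo[4.2.1] aldol that loses the enone conjugation and cannot dehydrate, so it should revert, while C8 is blocked by the C7=C8 alkene. Stoichiometric magnesium holds the product as 19, and the cold acidic quench should prevent retro-aldol cleavage or dehydration on work-up.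

Step 9
Reactants: 20 (3R,3aR,8aS)-3-hydroxy-6,8a-dimethyl-3-(propan-2-yl)-2,3,3a,7,8,8a-hexahydroazulen-4(1H)-one
Product: 21 (3R,3aR,8aS)-6,8a-dimethyl-3-(propan-2-yl)-3-[(triethylsilyl)oxy]-2,3,3a,7,8,8a-hexahydroazulen-4(1H)-one
Conditions: Et3SiOTf, 2,6-lutidine, CH2Cl2, −78 to 0 °C
Reagents that add atoms: triethylsilyl trifluoromethanesulfonate, CC[Si](CC)(CC)OS(=O)(=O)C(F)(F)F
Why: A silyl triflate with a hindered pyridine base silylates even a hindered tertiary alcohol without forming an alkoxide, so the retro-aldol channel stays closed and no stereocentre is touched.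

Step 10
Reactants: 21 (3R,3aR,8aS)-6,8a-dimethyl-3-(propan-2-yl)-3-[(triethylsilyl)oxy]-2,3,3a,7,8,8a-hexahydroazulen-4(1H)-one
Product: 23 (3R,3aR,8aR)-6,8a-dimethyl-3-(propan-2-yl)-3-[(triethylsilyl)oxy]-2,3,3a,5,8,8a-hexahydroazulen-4(1H)-one, via potassium dienolate 22 (not isolated)
Conditions: KOtBu, THF/t-BuOH, 0 °C; then inverse quench into AcOH, THF, −78 °C
Reagents that add atoms: none
Why: Kinetic deconjugation of an α,β-unsaturated ketone: equilibrating γ-deprotonation at ring C6 should give the more substituted endocyclic dienolate 22, and fast protonation at the α-carbon C8 delivers the C6=C7 isomer, C10 being spared because the carbonyl is tied up as the dienolate.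

Step 11
Reactants: 23 (3R,3aR,8aR)-6,8a-dimethyl-3-(propan-2-yl)-3-[(triethylsilyl)oxy]-2,3,3a,5,8,8a-hexahydroazulen-4(1H)-one
Product: 24 (3R,3aR,8aR)-3-hydroxy-6,8a-dimethyl-3-(propan-2-yl)-2,3,3a,5,8,8a-hexahydroazulen-4(1H)-one
Conditions: HF·pyridine, pyridine, THF, 0 °C to rt
Reagents that add atoms: none
Why: Buffered fluoride cleavage of the Si–O bond frees the C1 hydroxyl under weakly acidic conditions that should neither reconjugate the alkene nor trigger retro-aldol cleavage.

Step 12
Reactants: 24 (3R,3aR,8aR)-3-hydroxy-6,8a-dimethyl-3-(propan-2-yl)-2,3,3a,5,8,8a-hexahydroazulen-4(1H)-one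
Product: 26 (3R,3aS,4S,8aR)-6,8a-dimethyl-3-(propan-2-yl)-1,2,3,3a,4,5,8,8a-octahydroazulene-3,4-diol, via alkoxyborohydride 25 (not isolated)
Conditions: Me4NBH(OAc)3, MeCN/AcOH (1:1), −30 to 0 °C; then aq. KNaC4H4O6
Reagents that add atoms: none
Why: Hydroxyl-directed triacetoxyborohydride reduction: the C1 hydroxyl exchanges an acetate on boron and 25 delivers hydride within the molecule to the face of the C9 carbonyl that the C1 oxygen can reach, which should give the 1,3-anti diol with C9–OH β.

Step 13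
Reactants: 26 (3R,3aS,4S,8aR)-6,8a-dimethyl-3-(propan-2-yl)-1,2,3,3a,4,5,8,8a-octahydroazulene-3,4-diol
Product: 28 (3R,3aS,4S,8aR)-4-[(4-methoxybenzyl)oxy]-6,8a-dimethyl-3-(propan-2-yl)-1,2,3,3a,4,5,8,8a-octahydroazulen-3-ol, via sodium alkoxide 27 (not isolated)
Conditions: NaH (1.1 equiv), THF/DMF, 0 °C; then 4-MeOC6H4CH2Cl, Bu4NI (cat.), 0 °C to rt
Reagents that add atoms: 4-methoxybenzyl chloride, COc1ccc(CCl)cc1
Why: Williamson etherification should be selective for the secondary C9 oxygen because the tertiary C1 hydroxyl is far more hindered, and an ether is chosen because, unlike a silyl group, it cannot migrate to the C1 alkoxide in step 15.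

Step 14
Reactants: 29 4-(benzyloxy)-3-methoxybenzoic acid
Product: 30 4-(benzyloxy)-3-methoxybenzoyl chloride
Conditions: (COCl)2, DMF (cat.), CH2Cl2, 0 °C to rt
Reagents that add atoms: oxalyl chloride, ClC(=O)C(Cl)=O
Why: DMF-catalysed reaction with oxalyl chloride converts the carboxylic acid into the acid chloride while the benzyl aryl ether is inert.

Step 15
Reactants: 28 (3R,3aS,4S,8aR)-4-[(4-methoxybenzyl)oxy]-6,8a-dimethyl-3-(propan-2-yl)-1,2,3,3a,4,5,8,8a-octahydroazulen-3-ol; 30 4-(benzyloxy)-3-methoxybenzoyl chloride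
Product: 32 (3R,3aS,4S,8aR)-4-[(4-methoxybenzyl)oxy]-6,8a-dimethyl-3-(propan-2-yl)-1,2,3,3a,4,5,8,8a-octahydroazulen-3-yl 4-(benzyloxy)-3-methoxybenzoate, via potassium alkoxide 31 (not isolated)
Conditions: KN(SiMe3)2, THF, −78 °C; then 30, −78 to 0 °C
Reagents that add atoms: none
Why: Acylation of a pre-formed tertiary alkoxide with an aroyl chloride is the dependable way to esterify a hindered tertiary alcohol, and the C9 oxygen is inert as its benzyl-type ether.

Step 16
Reactants: 32 (3R,3aS,4S,8aR)-4-[(4-methoxybenzyl)oxy]-6,8a-dimethyl-3-(propan-2-yl)-1,2,3,3a,4,5,8,8a-octahydroazulen-3-yl 4-(benzyloxy)-3-methoxybenzoate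
Product: 33 (3R,3aS,4S,8aR)-4-hydroxy-6,8a-dimethyl-3-(propan-2-yl)-1,2,3,3a,4,5,8,8a-octahydroazulen-3-yl 4-(benzyloxy)-3-methoxybenzoate
Conditions: DDQ, CH2Cl2/pH 7 buffer (NaH2PO4/Na2HPO4), 0 °C
Reagents that add atoms: none
Why: Oxidative cleavage of the electron-rich 4-methoxybenzyl ether runs near neutrality, should spare the benzyl aryl ether and the alkene, and generates no alkoxide that could pull the acyl group from C1 to C9.

Step 17
Reactants: 33 (3R,3aS,4S,8aR)-4-hydroxy-6,8a-dimethyl-3-(propan-2-yl)-1,2,3,3a,4,5,8,8a-octahydroazulen-3-yl 4-(benzyloxy)-3-methoxybenzoate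
Product: 34 benzyl-protected epoxy ester: (1R,4R,6S,7R,9S,10S)-6,7-epoxy-9-hydroxy-1-isopropyl-4,7-dimethyldecahydroazulen-1-yl 4-(benzyloxy)-3-methoxybenzoate (target locants)
Conditions: VO(acac)2 (cat.), t-BuOOH, CH2Cl2, 0 °C to rt
Reagents that add atoms: tert-butyl hydroperoxide, CC(C)(C)OO
Why: Vanadium-catalysed hydroxyl-directed epoxidation of the homoallylic alcohol should transfer oxygen to the face of C6=C7 on which the C9 hydroxyl lies (β), setting C6 and C7 cis to C9–OH.

Step 18
Reactants: 34 benzyl-protected epoxy ester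
Product: 35 CNP0315707.1: (1R,4R,6S,7R,9S,10S)-6,7-epoxy-9-hydroxy-1-isopropyl-4,7-dimethyldecahydroazulen-1-yl 4-hydroxy-3-methoxybenzoate (target locants)
Conditions: H2 (1 atm), Pd/C, EtOAc, rt
Reagents that add atoms: none
Why: Hydrogenolysis of the benzyl aryl ether under neutral conditions should free the phenol without opening the trialkyl epoxide, cleaving the ester or inducing acyl migration.

Compound list

1 | 2,5-dimethylfuran | Cc1ccc(C)o1 | starting material
2 | 1,1,3-trichloropropan-2-one | ClCC(=O)C(Cl)Cl | starting material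
3 | 1,3-dichloro-2-oxidoallyl cation (oxyallyl zwitterion, not isolated) | [O-]C(=CCl)[CH+]Cl | intermediate
4 | 2,4-dichloro-1,5-dimethyl-8-oxabicyclo[3.2.1]oct-6-en-3-one (C2/C4 epimers, not isolated) | C[C@@]12C(Cl)C(=O)C(Cl)[C@@](C)(O1)C=C2 | intermediate
5 | meso-(1R,5S)-1,5-dimethyl-8-oxabicyclo[3.2.1]oct-6-en-3-one | C[C@@]12CC(=O)C[C@@](C)(O1)C=C2 | intermediate
6 | meso-(1R,5S)-1,5-dimethyl-8-oxabicyclo[3.2.1]octan-3-one | C[C@@]12CC(=O)C[C@@](C)(O1)CC2 | intermediate
7 | 6-hydroxy-3,6-dimethylcyclohept-2-en-1-one (racemic, not isolated) | CC1=CC(=O)CC(C)(O)CC1 | intermediate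
8 | 3,6-dimethylcyclohepta-2,6-dien-1-one (achiral, mirror-symmetric) | CC1=CC(=O)C=C(C)CC1 | intermediate
9 | 2-methylpropanoyl chloride (isobutyryl chloride) | CC(C)C(Cl)=O | starting material
10 | ethylene | C=C | starting material
11 | 1-chloro-4-methylpentan-3-one | CC(C)C(=O)CCCl | intermediate
12 | 2-(2-chloroethyl)-2-(propan-2-yl)-1,3-dioxolane | CC(C)C1(CCCl)OCCO1 | intermediate
13 | 2-(2-bromoethyl)-2-(propan-2-yl)-1,3-dioxolane | CC(C)C1(CCBr)OCCO1 | intermediate
14 | {2-[2-(propan-2-yl)-1,3-dioxolan-2-yl]ethyl}magnesium bromide (not isolated) | CC(C)C1(CC[Mg]Br)OCCO1 | intermediate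
15 | bromomagnesium C9–C10 dienolate of 16, (S) at C4 (not isolated) | CC(C)C1(CC[C@]2(C)CCC(C)=CC(O[Mg]Br)=C2)OCCO1 | intermediate
16 | (S)-3,6-dimethyl-6-{2-[2-(propan-2-yl)-1,3-dioxolan-2-yl]ethyl}cyclohept-2-en-1-one (not isolated) | CC(C)C1(CC[C@]2(C)CCC(C)=CC(=O)C2)OCCO1 | intermediate
17 | (S)-3,6-dimethyl-6-(4-methyl-3-oxopentyl)cyclohept-2-en-1-one | CC(C)C(=O)CC[C@]1(C)CCC(C)=CC(=O)C1 | intermediate
18 | bromomagnesium C9–C10 enolate of 17 (not isolated) | CC(C)C(=O)CC[C@]1(C)CCC(C)=CC(O[Mg]Br)=C1 | intermediate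
19 | chelated bromomagnesium C1 aldolate of 20 (not isolated) | Br[Mg]O[C@@]1(C(C)C)CC[C@]2(C)CCC(C)=CC(=O)[C@H]21 | intermediate
20 | (3R,3aR,8aS)-3-hydroxy-6,8a-dimethyl-3-(propan-2-yl)-2,3,3a,7,8,8a-hexahydroazulen-4(1H)-one; target locants 1R,4S,10R; C1–OH α, C10–H β, trans-fused, C9 ketone, C7=C8 | O[C@@]1(C(C)C)CC[C@]2(C)CCC(C)=CC(=O)[C@H]21 | intermediate
21 | (3R,3aR,8aS)-6,8a-dimethyl-3-(propan-2-yl)-3-[(triethylsilyl)oxy]-2,3,3a,7,8,8a-hexahydroazulen-4(1H)-one | CC[Si](CC)(CC)O[C@@]1(C(C)C)CC[C@]2(C)CCC(C)=CC(=O)[C@H]21 | intermediate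
22 | potassium C9=C8–C7=C6 dienolate of 21 (not isolated) | [K+].CC[Si](CC)(CC)O[C@@]1(C(C)C)CC[C@]2(C)CC=C(C)C=C([O-])[C@H]21 | intermediate
23 | (3R,3aR,8aR)-6,8a-dimethyl-3-(propan-2-yl)-3-[(triethylsilyl)oxy]-2,3,3a,5,8,8a-hexahydroazulen-4(1H)-one; C6=C7 | CC[Si](CC)(CC)O[C@@]1(C(C)C)CC[C@]2(C)CC=C(C)CC(=O)[C@H]21 | intermediate
24 | (3R,3aR,8aR)-3-hydroxy-6,8a-dimethyl-3-(propan-2-yl)-2,3,3a,5,8,8a-hexahydroazulen-4(1H)-one | O[C@@]1(C(C)C)CC[C@]2(C)CC=C(C)CC(=O)[C@H]21 | intermediate
25 | tetramethylammonium C1-alkoxy(diacetoxy)borohydride of 24 (not isolated) | C[N+](C)(C)C.CC(=O)O[BH-](OC(C)=O)O[C@@]1(C(C)C)CC[C@]2(C)CC=C(C)CC(=O)[C@H]21 | intermediate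
26 | (3R,3aS,4S,8aR)-6,8a-dimethyl-3-(propan-2-yl)-1,2,3,3a,4,5,8,8a-octahydroazulene-3,4-diol; target locants 1R,4R,9S,10S | O[C@@]1(C(C)C)CC[C@]2(C)CC=C(C)C[C@H](O)[C@H]21 | intermediate
27 | sodium C9 alkoxide of 26 (not isolated) | [Na+].O[C@@]1(C(C)C)CC[C@]2(C)CC=C(C)C[C@H]([O-])[C@H]21 | intermediate
28 | (3R,3aS,4S,8aR)-4-[(4-methoxybenzyl)oxy]-6,8a-dimethyl-3-(propan-2-yl)-1,2,3,3a,4,5,8,8a-octahydroazulen-3-ol | O[C@@]1(C(C)C)CC[C@]2(C)CC=C(C)C[C@H](OCc3ccc(OC)cc3)[C@H]21 | intermediate
29 | 4-(benzyloxy)-3-methoxybenzoic acid | COc1cc(C(=O)O)ccc1OCc1ccccc1 | starting material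
30 | 4-(benzyloxy)-3-methoxybenzoyl chloride | COc1cc(C(Cl)=O)ccc1OCc1ccccc1 | intermediate
31 | potassium C1 alkoxide of 28 (not isolated) | [K+].[O-][C@@]1(C(C)C)CC[C@]2(C)CC=C(C)C[C@H](OCc3ccc(OC)cc3)[C@H]21 | intermediate
32 | (3R,3aS,4S,8aR)-4-[(4-methoxybenzyl)oxy]-6,8a-dimethyl-3-(propan-2-yl)-1,2,3,3a,4,5,8,8a-octahydroazulen-3-yl 4-(benzyloxy)-3-methoxybenzoate | COc1cc(C(=O)O[C@@]2(C(C)C)CC[C@]3(C)CC=C(C)C[C@H](OCc4ccc(OC)cc4)[C@H]32)ccc1OCc1ccccc1 | intermediate
33 | (3R,3aS,4S,8aR)-4-hydroxy-6,8a-dimethyl-3-(propan-2-yl)-1,2,3,3a,4,5,8,8a-octahydroazulen-3-yl 4-(benzyloxy)-3-methoxybenzoate | COc1cc(C(=O)O[C@@]2(C(C)C)CC[C@]3(C)CC=C(C)C[C@H](O)[C@H]32)ccc1OCc1ccccc1 | intermediate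
34 | (1R,4R,6S,7R,9S,10S)-6,7-epoxy-9-hydroxy-1-isopropyl-4,7-dimethyldecahydroazulen-1-yl 4-(benzyloxy)-3-methoxybenzoate (target locants; epoxide β, C9–OH β, C1–O α) | COc1cc(C(=O)O[C@@]2(C(C)C)CC[C@]3(C)C[C@@H]4O[C@]4(C)C[C@H](O)[C@H]32)ccc1OCc1ccccc1 | intermediate
35 | CNP0315707.1, (1R,4R,6S,7R,9S,10S)-6,7-epoxy-9-hydroxy-1-isopropyl-4,7-dimethyldecahydroazulen-1-yl 4-hydroxy-3-methoxybenzoate (target locants) | COc1cc(C(=O)O[C@@]2(C(C)C)CC[C@]3(C)C[C@@H]4O[C@]4(C)C[C@H](O)[C@H]32)ccc1O | target

Total step count: 18. Longest linear sequence: 14 steps (1–3, 7–13, 15–18); steps 4–6 and step 14 are side branches.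

Steps most likely to fail

1. Step 8 (key step). The equilibrium may rest on the open diketone, the aldolate may lose water towards the C1=C10 dienone, the C2 enolate may close irreversibly onto C7 in a Michael sense, or the ring fusion may settle cis. The fallback replaces equilibration by a regiospecific, kinetically generated enolate; it sets out from magnesium enolate 15 (step 7, before the acid work-up) and comes back at 20. The enolate is silylated with Me3SiCl to the trimethylsilyl dienol ether F1. N-Bromosuccinimide (THF, −78 °C) brominates the enol ether terminus to the C10 bromo enone F2, and aqueous HCl in THF removes the dioxolane to give the bromo diketone F3. SmI2 (THF, −78 °C) then reduces the C–Br bond to the trivalent samarium enolate F4, fixed at C9–C10, which adds to the C1 ketone through a chelated transition state (intramolecular Reformatsky reaction); a cold AcOH quench should give 20. The samarium bridge again places the C1 oxygen cis to C9, and C10 stays epimerisable next to the ketone should the fusion need correcting.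

2. Step 10. Competing deprotonation at C10, followed by β-elimination of the silyloxy group or epimerisation, and reconjugation during the quench may erode the deconjugation. The fallback never exposes the free ketone to base; it sets out from 21 and comes back at 23. Soft enolisation with Me3SiOTf and Et3N (CH2Cl2, 0 °C to rt) should give the extended trimethylsilyl dienol ether F5. MeLi (THF, 0 °C) cleaves the O–Si bond to the lithium dienolate F6, and inverse addition to AcOH at −78 °C protonates it at C8 to give 23.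

3. Step 7. The β-ketal Grignard reagent may decompose by γ-elimination, add 1,2 without the catalyst, or meet weak facial discrimination at the disubstituted β-carbon. The fallback draws the nucleophile from an alkene instead of a halide; it sets out from 13 and comes back at 16. Dehydrobromination of 13 with KOtBu (THF, 0 °C) gives the vinyl ketal F7. Hydrozirconation with Cp2Zr(H)Cl (CH2Cl2, rt) gives the alkylzirconocene F8. Copper-catalysed enantioselective conjugate addition of F8 to 8 (CuCl, AgNTf2, chiral phosphoramidite, Et2O, rt) passes through the zirconium enolate F9 and should give 16 on aqueous work-up, which is hydrolysed to 17 exactly as in step 7.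

Further compounds

F1 | step 8 | (S)-trimethylsilyl dienol ether of 16, 2-{2-[1,4-dimethyl-6-(trimethylsilyloxy)cyclohepta-3,6-dien-1-yl]ethyl}-2-(propan-2-yl)-1,3-dioxolane | CC(C)C1(CC[C@]2(C)CCC(C)=CC(O[Si](C)(C)C)=C2)OCCO1
F2 | step 8 | 7-bromo-3,6-dimethyl-6-{2-[2-(propan-2-yl)-1,3-dioxolan-2-yl]ethyl}cyclohept-2-en-1-one (6S, bromide epimers at C10) | CC(C)C1(CC[C@]2(C)CCC(C)=CC(=O)C2Br)OCCO1
F3 | step 8 | 7-bromo-3,6-dimethyl-6-(4-methyl-3-oxopentyl)cyclohept-2-en-1-one (6S, bromide epimers at C10) | CC(C)C(=O)CC[C@]1(C)CCC(C)=CC(=O)C1Br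
F4 | step 8 | diiodosamarium C9–C10 enolate of 17 | CC(C)C(=O)CC[C@]1(C)CCC(C)=CC(O[Sm](I)I)=C1
F5 | step 10 | extended trimethylsilyl dienol ether of 21 (C9=C8, C7=C6) | CC[Si](CC)(CC)O[C@@]1(C(C)C)CC[C@]2(C)CC=C(C)C=C(O[Si](C)(C)C)[C@H]21
F6 | step 10 | lithium dienolate of 21 | [Li+].CC[Si](CC)(CC)O[C@@]1(C(C)C)CC[C@]2(C)CC=C(C)C=C([O-])[C@H]21
F7 | step 7 | 2-ethenyl-2-(propan-2-yl)-1,3-dioxolane | C=CC1(C(C)C)OCCO1
F8 | step 7 | chlorobis(cyclopentadienyl){2-[2-(propan-2-yl)-1,3-dioxolan-2-yl]ethyl}zirconium | CC(C)C1(CC[Zr](Cl)(C2C=CC=C2)C2C=CC=C2)OCCO1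
F9 | step 7 | chlorobis(cyclopentadienyl)zirconium C9–C10 enolate of 16 | CC(C)C1(CC[C@]2(C)CCC(C)=CC(O[Zr](Cl)(C3C=CC=C3)C3C=CC=C3)=C2)OCCO1
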